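The readings stem from a simulated flask on assumed constants; noise was put on by code.

**Two rates.** Target appears in the dusk run at a mean 0.0190 M/min up to 12.0 min, and in the winter run at 0.0347 M/min up to 6.00 min. I take these two rates because their windows end at similar conversions, 57% and 52%, and the charges of substrate and reagent match. The winter reading at 10.0 min is still rising, at 77%, but it lies beyond the window I chose. From 25.0 min in the dusk run and 15.0 min in the winter run, the readings sit at the plateau and carry no rate.

| setting | dusk | winter | flask |
|---|---|---|---|
| substrate | 0.40 M | 0.40 M | 0.40 M |
| reagent | 1.8 equiv | 1.8 equiv | 1.80 equiv |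
| free catalyst | 0.29 mol% | 0.66 mol% | 0.44 mol% |
| remark | run made earlier | run made earlier |  |

| run | time / min | target / % |
|---|---|---|
| dusk | 4.00 | 21 |
| dusk | 12.0 | 57 |
| dusk | 25.0 | 101 |
| dusk | 30.0 | 99 |
| dusk | 50.0 | 100 |
| dusk | 60.0 | 100 |
| dusk | 80.0 | 98 |
| winter | 6.00 | 52 |
| winter | 10.0 | 77 |
| winter | 15.0 | 100 |
| winter | 25.0 | 99 |
| winter | 30.0 | 101 |
| winter | 50.0 | 98 |
| winter | 80.0 | 101 |

(standard deviation of a reading: 1.5 percentage points)

* factor on the rate of making target when 5.0% of the substrate are converted if free catalyst is charged twice over
* factor on the rate when 5.0% of the substrate are converted if free catalyst is charged at 0.04 mol% instead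



**Catalyst order.** I define the apparent catalyst order n as the logarithm of the rate ratio over the logarithm of the loading ratio: 0.731. The rates differ by a factor of 1.83, the loadings by 2.28. This n is a reading, and it carries their scatter.

**My reckoning.** At 5.0% conversion, [substrate] and [reagent] are the same at every loading in the question. A loading factor raised to n therefore gives the rate factor. Doubling gives 1.66, and 0.04 mol% gives 0.173. Both loadings lie outside the two runs, the second far outside.

**The forecast.** It gives 1.49 (1.38 to 1.62) and 0.21 (0.13 to 0.32). It states that “the apparent order is about 0.6”, which differs from my n.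

**The result.** The simulation gives 1.70 for doubling and 0.133 for 0.04 mol%.

    reagent + free catalyst → catalyst intermediate A (k = 77.0 /M/min)
    catalyst intermediate A → by-product + catalyst intermediate B (k = 60.0 /min)
    substrate + catalyst intermediate B ⇌ catalyst intermediate C (K = 4.80 /M, k = 16000 /M/min)
    catalyst intermediate C → catalyst intermediate D (k = 1400 /min)
    catalyst intermediate D → free catalyst + target (k = 1300 /min)
    2 free catalyst ⇌ resting dimer (K = 1200 /M, k = 2700 /M/min)

**Order again.** Put back into n, doubling gives 0.770 and the low loading gives 0.841, higher than the first and than my 0.731. In the flask at 8.00 min, with target at 52.2%, the catalyst stands as resting dimer 43.5%, free catalyst 32.2%, catalyst intermediate A 21.1%, catalyst intermediate B 1.40%, catalyst intermediate C 0.904% and catalyst intermediate D 0.973%. By 40.0 min, substrate, the limiting reagent, is at 0%, reagent at 44.2%, and catalyst intermediate B holds 100% of the catalyst.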